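**Retrosynthetic overview**
1. The target acid comes from its methyl ester by hydrolysis in the last step. Both indole rings are bought intact, so the pyrrole is the only ring made, in the penultimate step.
2. The pyrrole comes from a 1,4-imino ketone by C–N ring closure (Paal–Knorr type). The imino ketone comes from an O-vinyl oxime by a [3,3] shift that makes the C3–C4 bond at the expense of the N–O bond.
3. Key disconnection: the enol C–O bond of the O-vinyl oxime. This leads to an α-oximino ketone (acetyl half, carries the nitrogen) and methyl indole-3-pyruvate (ester half). The N–O–C tether enforces cross-coupling and supplies the oxidation.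
4. The α-oximino ketone comes from α-nitrosation of 4-(indol-3-yl)butan-2-one, made from indole and methyl vinyl ketone. The keto ester comes from indole-3-pyruvic acid.

Assumption: the target has no stereocentre, so the goal is the single achiral structure shown and no stereocontrol is needed.

**Step 1**
Reactants: 1 indole; 2 methyl vinyl ketone
Product: 3 4-(1H-indol-3-yl)butan-2-one
Conditions: InCl3 (5 mol%), CH2Cl2, rt
Reagents that add atoms: none
Why: The Lewis acid-activated enone is attacked by the most nucleophilic indole carbon C3 (Friedel–Crafts-type Michael addition), which gives the 3-(3-oxobutyl)indole without N- or C2-alkylation and creates no stereocentre.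

**Step 2**
Reactants: 3 4-(1H-indol-3-yl)butan-2-one
Product: 5 (3E)-3-(hydroxyimino)-4-(1H-indol-3-yl)butan-2-one, via nitroso ketone 4 (not isolated)
Conditions: isopentyl nitrite (1.1 equiv), HCl (0.2 equiv, 4 M in dioxane), THF, −10 °C to rt
Reagents that add atoms: isopentyl nitrite, CC(C)CCON=O
Why: Acid-catalysed α-nitrosation of a methyl alkyl ketone goes through the more substituted enol, so NO+ is delivered to the methylene carbon (nitroso ketone 4), which tautomerises irreversibly to the conjugated α-oximino ketone with the hydroxyl anti to the acetyl group (classical isonitroso ketone synthesis, no stereocentre).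

**Step 3**
Reactants: 6 indole-3-pyruvic acid
Product: 8 methyl 3-(1H-indol-3-yl)-2-oxopropanoate, via potassium carboxylate 7 (not isolated)
Conditions: KHCO3 (1.2 equiv), MeI (1.5 equiv), DMF, 0 °C to rt, N2, dark
Reagents that add atoms: iodomethane, CI
Why: Bicarbonate deprotonates only the carboxylic acid (not the enol or the indole N–H), and potassium carboxylate 7 is O-methylated by SN2 attack on iodomethane (carboxylate alkylation), which avoids the strongly acidic or basic media that degrade this keto acid.

**Step 4**
Reactants: 5 (3E)-3-(hydroxyimino)-4-(1H-indol-3-yl)butan-2-one; 8 methyl 3-(1H-indol-3-yl)-2-oxopropanoate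
Product: 12 methyl 5-acetyl-3,4-di(1H-indol-3-yl)-1H-pyrrole-2-carboxylate, via O-vinyl oxime 9 (not isolated), via enehydroxylamine tautomer 10 (not isolated), via imino ketone 11 (not isolated)
Conditions: 5 (1.0 equiv), 8 (1.2 equiv), CSA (10 mol%), PhMe, Dean–Stark, 110 °C, N2
Reagents that add atoms: none
Why: Proposed new method: a dehydrative oxime O-alkenylation, in which acid catalysis adds the oxime O–H of 5 to the activated ketone carbonyl of 8 and azeotropic loss of water toward the indolylmethylene carbon gives the conjugated O-vinyl oxime 9 (the new C–O bond, which ties the two different halves together through an N–O–C tether), after which 9 follows the established course of O-vinyl oximes, namely tautomerisation to enehydroxylamine 10, [3,3]-sigmatropic shift that trades the weak N–O bond for the C3–C4 bond to give imino ketone 11, and Paal–Knorr-type attack of the imine nitrogen on the keto ester carbonyl with loss of water to the aromatic pyrrole, so that the N–O bond is the only oxidant, the sequence is redox-neutral and no stereocentre survives; the closest known reaction types are the Trofimov pyrrole synthesis (O-vinylation of a ketoxime by acetylene followed by the same [3,3] shift and cyclodehydration), the thermal rearrangement of preformed O-vinyl oximes to pyrroles and the Piloty–Robinson azine rearrangement, while direct condensation of an oxime with an enolisable α-keto ester to enter this manifold is the untested part.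

**Step 5**
Reactants: 12 methyl 5-acetyl-3,4-di(1H-indol-3-yl)-1H-pyrrole-2-carboxylate
Product: 14 5-acetyl-3,4-di(1H-indol-3-yl)-1H-pyrrole-2-carboxylic acid, via lithium carboxylate 13 (not isolated)
Conditions: LiOH·H2O (6 equiv), THF/MeOH/H2O (3:1:1), 45 °C; then 1 M HCl to pH 3, 0 °C
Reagents that add atoms: lithium hydroxide, [Li+].[OH-]
Why: Hydroxide attacks the ester carbonyl (saponification, BAc2) to give lithium carboxylate 13 while the acetyl ketone and the unprotected indoles are inert to aqueous base, and acidification liberates the free acid with no stereocentre involved.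

**Compound list**
1 | indole | c1ccc2[nH]ccc2c1 | starting material
2 | methyl vinyl ketone (but-3-en-2-one) | CC(=O)C=C | starting material
3 | 4-(1H-indol-3-yl)butan-2-one | CC(=O)CCc1c[nH]c2ccccc12 | intermediate
4 | 4-(1H-indol-3-yl)-3-nitrosobutan-2-one (racemic; not isolated) | CC(=O)C(N=O)Cc1c[nH]c2ccccc12 | intermediate
5 | (3E)-3-(hydroxyimino)-4-(1H-indol-3-yl)butan-2-one | CC(=O)/C(=N/O)Cc1c[nH]c2ccccc12 | intermediate
6 | indole-3-pyruvic acid (3-(1H-indol-3-yl)-2-oxopropanoic acid) | OC(=O)C(=O)Cc1c[nH]c2ccccc12 | starting material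
7 | potassium 3-(1H-indol-3-yl)-2-oxopropanoate (not isolated) | [K+].[O-]C(=O)C(=O)Cc1c[nH]c2ccccc12 | intermediate
8 | methyl 3-(1H-indol-3-yl)-2-oxopropanoate | COC(=O)C(=O)Cc1c[nH]c2ccccc12 | intermediate
9 | methyl (2Z)-3-(1H-indol-3-yl)-2-({[(2E)-1-(1H-indol-3-yl)-3-oxobutan-2-ylidene]amino}oxy)prop-2-enoate (not isolated) | COC(=O)/C(=C/c1c[nH]c2ccccc12)O/N=C(\Cc1c[nH]c2ccccc12)C(C)=O | intermediate
10 | methyl (2Z)-3-(1H-indol-3-yl)-2-({[1-(1H-indol-3-yl)-3-oxobut-1-en-2-yl]amino}oxy)prop-2-enoate (enamine geometry undefined; not isolated) | COC(=O)/C(=C/c1c[nH]c2ccccc12)ONC(=Cc1c[nH]c2ccccc12)C(C)=O | intermediate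
11 | methyl 5-imino-3,4-di(1H-indol-3-yl)-2,6-dioxoheptanoate (diastereomer mixture, both centres lost on aromatisation; not isolated) | COC(=O)C(=O)C(c1c[nH]c2ccccc12)C(c1c[nH]c2ccccc12)C(=N)C(C)=O | intermediate
12 | methyl 5-acetyl-3,4-di(1H-indol-3-yl)-1H-pyrrole-2-carboxylate | COC(=O)c1[nH]c(C(C)=O)c(-c2c[nH]c3ccccc23)c1-c1c[nH]c2ccccc12 | intermediate
13 | lithium 5-acetyl-3,4-di(1H-indol-3-yl)-1H-pyrrole-2-carboxylate (not isolated) | [Li+].[O-]C(=O)c1[nH]c(C(C)=O)c(-c2c[nH]c3ccccc23)c1-c1c[nH]c2ccccc12 | intermediate
14 | 5-acetyl-3,4-di(1H-indol-3-yl)-1H-pyrrole-2-carboxylic acid | CC(=O)c1[nH]c(C(=O)O)c(-c2c[nH]c3ccccc23)c1-c1c[nH]c2ccccc12 | target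

**Total step count:** 5. **Longest linear sequence:** 4 (steps 1, 2, 4, 5); step 3 is a one-step branch.

**Steps most likely to fail**

Step 4 (the proposed new step). The oxime oxygen of 5 is a weak nucleophile and water has to be lost next to an ester. Self-aldol of 8, oxime exchange between 5 and 8 (which would open the way to homo-coupled pyrroles), or Beckmann-type fragmentation of 5 may therefore compete. The fallback uses known chemistry, sets out from 5 and returns at 12; it makes the C–O bond first and the alkene afterwards.
- Rh2(OAc)4-catalysed O–H insertion of methyl 2-diazo-2-(dimethoxyphosphoryl)acetate into the oxime of 5 (CH2Cl2, 40 °C) gives racemic methyl 2-(dimethoxyphosphoryl)-2-({[(2E)-1-(1H-indol-3-yl)-3-oxobutan-2-ylidene]amino}oxy)acetate F1.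
- Horner–Wadsworth–Emmons olefination of F1 with commercial tert-butyl 3-formyl-1H-indole-1-carboxylate (LiCl, DBU, MeCN, 0 °C to rt) gives tert-butyl 3-[(1Z)-3-methoxy-2-({[(2E)-1-(1H-indol-3-yl)-3-oxobutan-2-ylidene]amino}oxy)-3-oxoprop-1-en-1-yl]-1H-indole-1-carboxylate F2. The carbamate is used because the free 3-formylindole is too poor an electrophile; either alkene isomer is usable.
- Heating F2 in PhMe (90–110 °C) triggers the documented O-vinyl oxime [3,3] shift and cyclodehydration to tert-butyl 3-[5-acetyl-4-(1H-indol-3-yl)-2-(methoxycarbonyl)-1H-pyrrol-3-yl]-1H-indole-1-carboxylate F3.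
- K2CO3 in MeOH (rt) removes the indole carbamate and gives 12.

Step 2. The free indole can be N-nitrosated, and some nitrosation at the methyl group is possible. The fallback sets out from 2 and 1 and returns at 5; it installs the oxime before the indole is present.
- Hydrochlorination of 2 (HCl, Et2O, 0 °C) gives 4-chlorobutan-2-one F4.
- Nitrosation (isopentyl nitrite, cat. HCl, Et2O, 0 °C) gives 4-chloro-3-(hydroxyimino)butan-2-one F5 (oxime geometry uncontrolled and irrelevant).
- Na2CO3 in CH2Cl2 (rt) eliminates HCl to the transient 3-nitrosobut-3-en-2-one F6, to which indole 1 (3 equiv) adds through C3 (conjugate addition to a nitrosoalkene), giving 5 directly.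

Step 3. Keto acid 6 is labile (air oxidation, self-condensation), and some enol O-methylation is possible. The fallback sets out from 1 and returns at 8; it builds the pyruvate side chain on indole instead of esterifying the keto acid.
- Methyl bromopyruvate and NH2OH·HCl (CHCl3/MeOH, rt) give methyl 3-bromo-2-(hydroxyimino)propanoate F7.
- With Na2CO3 in CH2Cl2, F7 forms methyl 2-nitrosoprop-2-enoate F8 in situ, which alkylates indole 1 at C3 to give methyl 2-(hydroxyimino)-3-(1H-indol-3-yl)propanoate F9.
- Reductive deoximation with TiCl3 (trivalent titanium) and NH4OAc in aqueous THF at rt gives 8.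

**Further compounds**
F1 | step 4 | methyl 2-(dimethoxyphosphoryl)-2-({[(2E)-1-(1H-indol-3-yl)-3-oxobutan-2-ylidene]amino}oxy)acetate (racemic) | COC(=O)C(O/N=C(\Cc1c[nH]c2ccccc12)C(C)=O)P(=O)(OC)OC
F2 | step 4 | tert-butyl 3-[(1Z)-3-methoxy-2-({[(2E)-1-(1H-indol-3-yl)-3-oxobutan-2-ylidene]amino}oxy)-3-oxoprop-1-en-1-yl]-1H-indole-1-carboxylate | COC(=O)/C(=C/c1cn(C(=O)OC(C)(C)C)c2ccccc12)O/N=C(\Cc1c[nH]c2ccccc12)C(C)=O
F3 | step 4 | tert-butyl 3-[5-acetyl-4-(1H-indol-3-yl)-2-(methoxycarbonyl)-1H-pyrrol-3-yl]-1H-indole-1-carboxylate | COC(=O)c1[nH]c(C(C)=O)c(-c2c[nH]c3ccccc23)c1-c1cn(C(=O)OC(C)(C)C)c2ccccc12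
F4 | step 2 | 4-chlorobutan-2-one | CC(=O)CCCl
F5 | step 2 | 4-chloro-3-(hydroxyimino)butan-2-one | CC(=O)C(CCl)=NO
F6 | step 2 | 3-nitrosobut-3-en-2-one | CC(=O)C(=C)N=O
F7 | step 3 | methyl 3-bromo-2-(hydroxyimino)propanoate | COC(=O)C(CBr)=NO
F8 | step 3 | methyl 2-nitrosoprop-2-enoate | COC(=O)C(=C)N=O
F9 | step 3 | methyl 2-(hydroxyimino)-3-(1H-indol-3-yl)propanoate | COC(=O)C(Cc1c[nH]c2ccccc12)=NO
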